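**Assumption:** the target has no stereocentre and no stereogenic axis (the 4-methoxyphenyl ring is symmetric about the biaryl bond), so it is achiral and needs no stereocontrol; 6,7-dibromonaphthalene-2,3-diol 1 is taken as a catalogue compound.

## Retrosynthetic overview

1. Target 9 ⇒ bis-formamide 8 (O-debenzylation last) ⇒ diamine 7 (two N-formylations).
2. 7 ⇒ Suzuki disconnection of the C1–aryl bond: bromodiamine 5 + 4-methoxyphenylboronic acid 6.
3. 5 ⇒ amine-directed C1 bromination of the symmetric diamine 4.
4. 4 ⇒ double C–N coupling of dibromide 2 ⇒ benzylation of diol 1.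
5. No ring is formed: both naphthalene rings are bought intact in 1, and the anisyl ring arrives with 6.

## Route

Step 1
Reactants: 1 6,7-dibromonaphthalene-2,3-diol
Product: 2 2,3-bis(benzyloxy)-6,7-dibromonaphthalene
Conditions: BnBr, K2CO3, DMF, 60 °C
Reagents that add atoms: benzyl bromide BrCc1ccccc1
Why: Williamson ether synthesis of both naphthol oxygens; the benzyl ethers tolerate the strong base, palladium couplings and bromination that follow and are removed at the end by neutral hydrogenolysis without touching the anisyl methyl ether (no stereocentre arises here or in any later step).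

Step 2
Reactants: 2 2,3-bis(benzyloxy)-6,7-dibromonaphthalene
Product: 4 6,7-bis(benzyloxy)naphthalene-2,3-diamine, via bis-ketimine 3 (not isolated)
Conditions: Ph2C=NH, Pd2(dba)3, rac-BINAP, NaOtBu, PhMe, 100 °C; then HCl (cat.), wet THF, rt
Reagents that add atoms: benzophenone imine N=C(c1ccccc1)c1ccccc1
Why: Double Buchwald–Hartwig amination with benzophenone imine as an ammonia surrogate (ortho-dibromoarenes couple twice with this nucleophile under BINAP ligation), after which catalytic acid hydrolyses both N-aryl ketimines to the free ortho-diamine.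

Step 3
Reactants: 4 6,7-bis(benzyloxy)naphthalene-2,3-diamine
Product: 5 6,7-bis(benzyloxy)-1-bromonaphthalene-2,3-diamine
Conditions: NBS (1.0 equiv, slow addition), DMF, −40 to 0 °C
Reagents that add atoms: N-bromosuccinimide O=C1CCC(=O)N1Br
Why: Electrophilic aromatic bromination in which the amino groups, the strongest donors, direct to the ortho alpha-positions C1 and C4 (equivalent by symmetry), and the first bromine deactivates the ring enough that one equivalent in the cold stops mainly at the monobromide.

Step 4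
Reactants: 5 6,7-bis(benzyloxy)-1-bromonaphthalene-2,3-diamine, 6 4-methoxyphenylboronic acid
Product: 7 6,7-bis(benzyloxy)-1-(4-methoxyphenyl)naphthalene-2,3-diamine
Conditions: Pd(PPh3)4, K2CO3, 1,4-dioxane/H2O, 90 °C
Reagents that add atoms: none
Why: Suzuki–Miyaura cross-coupling by oxidative addition of the C1–Br bond to zerovalent palladium and transmetalation with the arylboronate, a reaction that tolerates free ortho-diamines and 2-amino-1-bromonaphthalenes.

Step 5
Reactants: 7 6,7-bis(benzyloxy)-1-(4-methoxyphenyl)naphthalene-2,3-diamine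
Product: 8 N,N'-[6,7-bis(benzyloxy)-1-(4-methoxyphenyl)naphthalene-2,3-diyl]diformamide
Conditions: AcOCHO (preformed, excess), THF, −15 to 0 °C
Reagents that add atoms: acetic formic anhydride CC(=O)OC=O
Why: N-Formylation with a mixed anhydride, in which both amines attack the more electrophilic formyl carbonyl, while the low temperature and absence of strong acid keep the ortho-bis(formamide) from cyclodehydrating to a naphthimidazole.

Step 6
Reactants: 8 N,N'-[6,7-bis(benzyloxy)-1-(4-methoxyphenyl)naphthalene-2,3-diyl]diformamide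
Product: 9 Melanocin E (N,N'-[6,7-dihydroxy-1-(4-methoxyphenyl)naphthalene-2,3-diyl]diformamide)
Conditions: H2 (1 atm), Pd/C, THF/MeOH, rt
Reagents that add atoms: none
Why: Catalytic hydrogenolysis of the two benzyl ethers under neutral conditions, which leaves the formamides, the aryl methyl ether and the naphthalene core untouched and gives the air-sensitive catechol directly (work-up under argon).

## Compound list

1 | 6,7-dibromonaphthalene-2,3-diol | Oc1cc2cc(Br)c(Br)cc2cc1O | starting material
2 | 2,3-bis(benzyloxy)-6,7-dibromonaphthalene | Brc1cc2cc(OCc3ccccc3)c(OCc3ccccc3)cc2cc1Br | intermediate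
3 | N,N'-[6,7-bis(benzyloxy)naphthalene-2,3-diyl]bis(1,1-diphenylmethanimine) | c1ccc(cc1)C(=Nc1cc2cc(OCc3ccccc3)c(OCc3ccccc3)cc2cc1N=C(c1ccccc1)c1ccccc1)c1ccccc1 | intermediate
4 | 6,7-bis(benzyloxy)naphthalene-2,3-diamine | Nc1cc2cc(OCc3ccccc3)c(OCc3ccccc3)cc2cc1N | intermediate
5 | 6,7-bis(benzyloxy)-1-bromonaphthalene-2,3-diamine | Nc1cc2cc(OCc3ccccc3)c(OCc3ccccc3)cc2c(Br)c1N | intermediate
6 | 4-methoxyphenylboronic acid | COc1ccc(B(O)O)cc1 | starting material
7 | 6,7-bis(benzyloxy)-1-(4-methoxyphenyl)naphthalene-2,3-diamine | COc1ccc(-c2c(N)c(N)cc3cc(OCc4ccccc4)c(OCc4ccccc4)cc23)cc1 | intermediate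
8 | N,N'-[6,7-bis(benzyloxy)-1-(4-methoxyphenyl)naphthalene-2,3-diyl]diformamide | COc1ccc(-c2c(NC=O)c(NC=O)cc3cc(OCc4ccccc4)c(OCc4ccccc4)cc23)cc1 | intermediate
9 | Melanocin E, N,N'-[6,7-dihydroxy-1-(4-methoxyphenyl)naphthalene-2,3-diyl]diformamide | COc1ccc(-c2c(NC=O)c(NC=O)cc3cc(O)c(O)cc23)cc1 | target

## Summary

Total step count: 6. Longest linear sequence: 6 steps (1 → 2 → 4 → 5 → 7 → 8 → 9).

## Steps most likely to fail

**Step 3 (monobromination).** The diamine 4 has two equivalent reactive sites and is easily oxidised, so the 1,4-dibromide and quinoid by-products may erode the yield. The fallback sets out from 2 and comes back at 7; it introduces the two nitrogens one at a time so that only one position is ever open to halogenation. Coupling 2 with one equivalent of benzophenone imine (Pd2(dba)3, rac-BINAP, NaOtBu, PhMe, 80 °C) gives N-[6,7-bis(benzyloxy)-3-bromonaphthalen-2-yl]-1,1-diphenylmethanimine F1; the second C–Br bond, now ortho to a bulky donor, reacts much more slowly. Hydrolysis (cat. HCl, wet THF) gives 6,7-bis(benzyloxy)-3-bromonaphthalen-2-amine F2. NIS in DMF iodinates the only free position ortho to the amine and gives 6,7-bis(benzyloxy)-3-bromo-1-iodonaphthalen-2-amine F3. A Suzuki coupling with 6 that is selective for the C–I bond (Pd(PPh3)4, Na2CO3, dioxane/H2O, 70 °C) gives 6,7-bis(benzyloxy)-3-bromo-1-(4-methoxyphenyl)naphthalen-2-amine F4. Copper-catalysed amination of the remaining C–Br bond with aqueous NH3 (CuI, L-proline, K2CO3, DMSO, 90 °C) then gives 7.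

**Step 2 (double amination).** The second C–N coupling, ortho to the first ketimine, may stall. The fallback sets out from 2 and comes back at 4; it replaces palladium amination by copper azidation and reduction. Treating 2 with NaN3, CuI, sodium L-ascorbate and N,N'-dimethylethylenediamine in EtOH/H2O at 90 °C gives 2,3-diazido-6,7-bis(benzyloxy)naphthalene F5 (any azide already reduced in the flask converges on the same product). Zn and NH4Cl in EtOH/H2O then reduce it to 4 without touching the benzyl ethers.

**Step 4 (Suzuki coupling on the free ortho-diamine).** Chelation of palladium by the diamine or its oxidation may give low conversion. The fallback sets out from 5 and comes back at 7; it masks the diamine as a heterocycle for the coupling. Ring closure of 5 with SOCl2 and Et3N in CH2Cl2 gives 6,7-bis(benzyloxy)-4-bromonaphtho[2,3-c][1,2,5]thiadiazole F6. Suzuki coupling with 6 (Pd(PPh3)4, K2CO3, PhMe/H2O, 90 °C) gives 6,7-bis(benzyloxy)-4-(4-methoxyphenyl)naphtho[2,3-c][1,2,5]thiadiazole F7. Zn in AcOH at 60 °C cleaves the N–S bonds and returns the free diamine 7.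

## Further compounds

F1 | step 3 | N-[6,7-bis(benzyloxy)-3-bromonaphthalen-2-yl]-1,1-diphenylmethanimine | Brc1cc2cc(OCc3ccccc3)c(OCc3ccccc3)cc2cc1N=C(c1ccccc1)c1ccccc1
F2 | step 3 | 6,7-bis(benzyloxy)-3-bromonaphthalen-2-amine | Nc1cc2cc(OCc3ccccc3)c(OCc3ccccc3)cc2cc1Br
F3 | step 3 | 6,7-bis(benzyloxy)-3-bromo-1-iodonaphthalen-2-amine | Nc1c(Br)cc2cc(OCc3ccccc3)c(OCc3ccccc3)cc2c1I
F4 | step 3 | 6,7-bis(benzyloxy)-3-bromo-1-(4-methoxyphenyl)naphthalen-2-amine | COc1ccc(-c2c(N)c(Br)cc3cc(OCc4ccccc4)c(OCc4ccccc4)cc23)cc1
F5 | step 2 | 2,3-diazido-6,7-bis(benzyloxy)naphthalene | [N-]=[N+]=Nc1cc2cc(OCc3ccccc3)c(OCc3ccccc3)cc2cc1N=[N+]=[N-]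
F6 | step 4 | 6,7-bis(benzyloxy)-4-bromonaphtho[2,3-c][1,2,5]thiadiazole | Brc1c2cc(OCc3ccccc3)c(OCc3ccccc3)cc2cc2nsnc12
F7 | step 4 | 6,7-bis(benzyloxy)-4-(4-methoxyphenyl)naphtho[2,3-c][1,2,5]thiadiazole | COc1ccc(-c2c3cc(OCc4ccccc4)c(OCc4ccccc4)cc3cc3nsnc23)cc1
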